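Readings and results come from a simulation with made-up constants; the scatter is artificial.

The pitfall in a flask that stalls is to follow L and G each along its own curve, when the question asks for their share.

| flask | Q | D | remark | time |
|---|---|---|---|---|
| north-east | 0.091 M | 1 equiv | run made earlier |  |
| south | 0.091 M | 2.2 equiv | run made earlier |  |
| flask | 0.091 M | 1.50 equiv |  | 3.0 d |

| run | time / d | L / % | G / % | Q / % |
|---|---|---|---|---|
| north-east | 0.125 | 17 | 11 | 53 |
| north-east | 0.333 | 32 | 14 | 30 |
| north-east | 0.625 | 34 | 16 | 27 |
| north-east | 1.04 | 36 | 17 | 21 |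
| north-east | 1.67 | 37 | 16 | 26 |
| north-east | 2.08 | 32 | 23 | 22 |
| north-east | 2.50 | 30 | 16 | 25 |
| south | 0.208 | 42 | 23 | 25 |
| south | 0.333 | 45 | 24 | 14 |
| south | 0.417 | 47 | 31 | 14 |
| south | 0.625 | 49 | 27 | 10 |
| south | 1.04 | 48 | 29 | 12 |
| south | 1.67 | 49 | 29 | 11 |
| south | 2.50 | 51 | 25 | 15 |

(readings scatter by 2 percentage points)

1. share of L in L plus G at 8.0 min
2. share of L in L plus G at 2.5 h
3. share of L in L plus G at 3.0 d



I set two rates side by side, that of making L and that of making G. I took both to draw on Q with D, so that the amounts of Q and D present multiply the two rates alike and their ratio, the selectivity factor, carries neither time nor loading. The readings allowed this. Summed over each run, the share of L in L plus G came to 65.9 % in the north-east run and 63.8 % in the south run, a gap of 2.1 percentage points, while one reading scatters by 2 points. So I averaged them into the branching share, 64.8 %, and committed to it at each asked time in the new flask.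

The forecast, saying “The share of L looks flat in both runs”, gave 64 %, 65 % and 65 %.

The new flask gave 63.8 %, 63.9 % and 65.2 %.

    Q + D ⇌ L (K = 43.0 /M, k = 0.0203 /M/min)
    Q + D ⇌ G (K = 22.7 /M, k = 0.0115 /M/min)
    D → J (k = 1.54 × 10⁻⁴ /min)
    L → X (k = 2.36 × 10⁻⁶ /min)
    Q ⇌ E (K = 0.962, k = 0.00170 /min)

By 0.300 d, with Q and D running forward to L and to G and Q also passing into E, this flask held L 35.8 %, G 20.1 % and E 21.0 %. D kept passing into J and stood at 30.8 % of its own charge at 3.00 d, while G after its highest at 1.10 d and L after its highest at 1.29 d ran back towards Q and D; at 3.00 d the branching share of 64.8 % applied to the L plus G then present gives L 39.2 %, and this flask held 39.5 %. In the neighbouring flask at 0.023 M of Q, the same share of its L plus G at 3.00 d gives 22.2 %, and that flask held L 22.3 %.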